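All constants are made up; the rest is arithmetic.

In a one-step world substrate meets reagent and nothing else, so a flask heads for target equal to the reagent charge, 80.0% of the substrate put in.

    substrate + reagent → target + by-product (k1 = 159 M⁻¹ s⁻¹)
    2 substrate → homo dimer (k2 = 66.0 M⁻¹ s⁻¹)

| flask | substrate | reagent | time | remark |
|---|---|---|---|---|
| south-east | 2.0 mM | 1.60 mM (fed, over 32.0 s) | 40 s | a stirred flask in which reagent is dosed at a steady rate over 32.0 s without added volume, worked up at 40 s |
| north-west | 2.0 mM | 1.60 mM | 40 s | everything together in a closed stirred flask, run for 40 s |
| north | 2.0 mM | 1.60 mM |  | one stirred flow tank at steady state, fed with the mixture as stated, mean residence time 40 s |
| east | 2.0 mM (fed, over 32.0 s) | 1.60 mM | 40 s | all but substrate at the start; substrate goes in evenly over 32.0 s, the run ends at 40 s |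

- in percentages every species weighs as the substrate in it: one homo dimer counts as two
- where a step has two of a species, its rate is k times that concentration squared, and two are used at each turn
- the stated concentrations are those of everything mixed, before any reaction; amounts are the same in each set-up
- the feed brings no volume worth counting
- run time (south-east): 40 s

1. the set-up with the highest amount of target at the outlet or at the end, in percent of the substrate put in ("none" if the first two lie within 2 percentage points) (south-east / north-west / north / east / none)
2. amount of target at the outlet or at the end, in percent of the substrate put in, south-east
3. amount of target at the outlet or at the end, in percent of the substrate put in, north-west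
4. amount of target at the outlet or at the end, in percent of the substrate put in, north
5. amount of target at the outlet or at the end, in percent of the substrate put in, east

For south-east to stand on top, dosed reagent has to reach the substrate before dimerisation has taken it. In south-east, with dimerisation as its sole loss, the reciprocal of [substrate] grows linearly from that of the charge at 132 M⁻¹ s⁻¹, which is the rate law integrated, and the first half-life is 3.79 s. Substrate's pull towards homo dimer, per unit of substrate, soon tends to the reciprocal of elapsed time. Its pseudo-first-order pull towards target is the first constant times [reagent], which this reckoning lets climb with time as reagent enters at 0.0500 mM s⁻¹, its use neglected. Setting these two approximate pulls equal gives the handover time 11.2 s, the square root of the reciprocal of that constant times the dosing rate; the substrate charge does not enter this estimate. A lead for south-east asks for a handover below the half-life, but here the handover is longer, by a factor of 2.96.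

The reckoning made here takes target in south-east as the substrate still standing at the handover, with dimerisation as its sole loss until then: 0.505 mM, or 25.2% of the charge. It prices no other set-up.

The forecast gives 27% for south-east, lower than the others, with north-west 59.4%, north 54.2% and east 66%, so east comes first, since “keeping substrate scarce against a full charge of reagent (east) favours the target”. The reckoning here lies lower on south-east.

The simulation puts east first at 66.5%, then north-west 59.5%, north 54.3% and south-east 25.7%.

South-east ends with by-product 0.514 mM, beside the 0.505 mM reckoned. The neighbour flask is south-east with 3.4 mM of substrate, and its handover stays at 11.2 s. The same reckoning gives 0.564 mM, or 16.6% of its charge. That flask gives 16.7% target, with by-product 0.569 mM and homo dimer 83.0%.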